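**Retrosynthetic overview**
1. Feature (lignan numbering): in the 7'-deoxy skeleton, the carbinol carbon C7' is a benzylic CH2 on the 3,4-dimethoxyphenyl ring B, para to its 4'-OMe. It lies γ to the carboxyl carbon C9 (C2 of lactone ring C) along C9–C8–C8'–C7'. The other benzylic carbon, C7 on guaiacyl ring A, is only β to C9.
2. Last disconnection: ring C (the 9,9'-lactone) of 19 comes from the isomeric 9,7'-lactone (ring D) by O-to-O acyl transfer from the C7' oxygen to the freed C9' oxygen. No bond at a stereocentre is broken.
3. Key disconnection: the C7'–O bond of ring D is made by two-electron anodic oxidation of ring B in seco acid 15, with the C9 carboxylate capturing the C7' cation.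
4. 15 goes back to 11 (ring C opened, C9'–OH silylated, ring A phenol acetylated). 11 goes back to trans-selective alkylation of (R)-lactone 6 with bromide 8, and 6 to a Stobbe half-ester and an asymmetric hydrogenation.
5. Ring order: ring C is closed (step 3) and opened (step 7), ring D is closed (step 10), and ring C closes again as ring D opens (step 12).

Key step: step 10

Assumption: (S,S)-Et-DuPhos is taken to give the (R)-acid 4, by analogy with the sense of induction known for itaconates. If a test run shows the opposite sense, the (R,R)-ligand is used and nothing else changes.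

Step 1
Reactants: 1 veratraldehyde; 2 dimethyl succinate
Product: 3 (E)-4-(3,4-dimethoxyphenyl)-3-(methoxycarbonyl)but-3-enoic acid
Conditions: NaOMe (1.2 equiv), MeOH, reflux; then aq. HCl
Reagents that add atoms: none
Why: Stobbe condensation, in which the succinate enolate adds to the aldehyde, the aldolate closes to a paraconic ester, and base-induced ring opening gives the half-ester with the aryl group trans to the ester (E) for steric reasons.

Step 2
Reactants: 3 (E)-4-(3,4-dimethoxyphenyl)-3-(methoxycarbonyl)but-3-enoic acid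
Product: 4 (R)-4-(3,4-dimethoxyphenyl)-3-(methoxycarbonyl)butanoic acid
Conditions: [Rh(cod)((S,S)-Et-DuPhos)]BF4 (0.2 mol %), NaOMe (10 mol %), H2 (6 bar), MeOH, rt
Reagents that add atoms: none
Why: Rhodium-catalysed asymmetric hydrogenation of an itaconate-type half-ester, in which olefin and carboxylate chelate the cationic bisphospholane–rhodium centre so that H2 reaches one olefin face and C8' is set as (R).

Step 3
Reactants: 4 (R)-4-(3,4-dimethoxyphenyl)-3-(methoxycarbonyl)butanoic acid
Product: 6 (R)-4-(3,4-dimethoxybenzyl)dihydrofuran-2(3H)-one, via hydroxy acid 5 (not isolated)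
Conditions: LiOH (1.0 equiv), MeOH, evaporate; LiBH4 (1.5 equiv), THF, 0 to 40 °C; then 2 M HCl, rt
Reagents that add atoms: none
Why: Chemoselective borohydride reduction, since LiBH4 reduces the methyl ester but not the lithium carboxylate, followed by acid-promoted lactonisation of the γ-hydroxy acid (5-exo-trig) that leaves the stereocentre untouched.

Step 4
Reactants: 7 [4-(benzyloxy)-3-methoxyphenyl]methanol
Product: 8 1-(benzyloxy)-4-(bromomethyl)-2-methoxybenzene
Conditions: PBr3 (0.4 equiv), Et2O, 0 °C; used at once
Reagents that add atoms: phosphorus tribromide, BrP(Br)Br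
Why: Alcohol-to-bromide exchange with PBr3 (SN2 displacement on the phosphite ester), which is reliable for an electron-rich benzylic alcohol when run cold and the bromide is not stored.

Step 5
Reactants: 6 (R)-4-(3,4-dimethoxybenzyl)dihydrofuran-2(3H)-one; 8 1-(benzyloxy)-4-(bromomethyl)-2-methoxybenzene
Product: 10 (3R,4R)-3-[4-(benzyloxy)-3-methoxybenzyl]-4-(3,4-dimethoxybenzyl)dihydrofuran-2(3H)-one, via lithium enolate 9 (not isolated)
Conditions: LiN(SiMe3)2 (1.05 equiv), THF, −78 °C; then 8, −78 to −20 °C
Reagents that add atoms: none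
Why: Diastereoselective lactone enolate alkylation, in which the bromide approaches the planar enolate on the face away from the C4 benzyl group and so sets C3 (C8) as (R), trans to C4.

Step 6
Reactants: 10 benzyl ether
Product: 11 (3R,4R)-4-(3,4-dimethoxybenzyl)-3-(4-hydroxy-3-methoxybenzyl)dihydrofuran-2(3H)-one
Conditions: H2 (1 atm), 10% Pd/C, EtOAc/EtOH, rt
Reagents that add atoms: none
Why: Catalytic hydrogenolysis of an aryl benzyl ether, to which the lactone, the methyl ethers and both stereocentres are inert, and which gives a natural product whose rotation can serve as a check of identity and enantiopurity.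

Step 7
Reactants: 11 (3R,4R)-4-(3,4-dimethoxybenzyl)-3-(4-hydroxy-3-methoxybenzyl)dihydrofuran-2(3H)-one
Product: 13 tert-butyldimethylsilyl (2R,3R)-4-(tert-butyldimethylsilyloxy)-2-[4-(tert-butyldimethylsilyloxy)-3-methoxybenzyl]-3-(3,4-dimethoxybenzyl)butanoate, via disodium salt 12 (not isolated)
Conditions: NaOH (2.05 equiv), THF/H2O, rt; evaporate, dry with toluene; TBSCl (4 equiv), imidazole (8 equiv), DMF, rt
Reagents that add atoms: sodium hydroxide, [Na+].[OH-]; tert-butyldimethylsilyl chloride (TBSCl), CC(C)(C)[Si](C)(C)Cl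
Why: Lactone saponification followed by exhaustive silylation, since the γ-hydroxy acid cannot close again while its carboxyl group is an anion, and TBSCl/imidazole then caps the primary alcohol, the phenoxide and the carboxylate together.

Step 8
Reactants: 13 tris-silyl compound
Product: 14 (2R,3R)-4-(tert-butyldimethylsilyloxy)-3-(3,4-dimethoxybenzyl)-2-(4-hydroxy-3-methoxybenzyl)butanoic acid
Conditions: K2CO3 (3 equiv), MeOH/THF/H2O, rt; then 1 M HCl to pH 4–5, 0 °C, extract at once
Reagents that add atoms: none
Why: Selective solvolysis of silyl groups by leaving-group ability, in which aqueous methanolic carbonate cleaves the silyl ester and the aryl silyl ether (stabilised oxygen anions) but leaves the primary alkyl TBS ether that keeps ring C from closing again.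

Step 9
Reactants: 14 phenol acid
Product: 15 (2R,3R)-2-(4-acetoxy-3-methoxybenzyl)-4-(tert-butyldimethylsilyloxy)-3-(3,4-dimethoxybenzyl)butanoic acid
Conditions: NaOH (2.1 equiv), Ac2O (1.5 equiv), THF/H2O, 0 °C; then 1 M HCl to pH 4, 0 °C
Reagents that add atoms: acetic anhydride, CC(=O)OC(C)=O
Why: Schotten–Baumann-type acetylation, in which only the phenoxide stays acylated in cold aqueous base because any mixed anhydride at the carboxylate is hydrolysed back, and the acetate lowers the electron density of ring A for the next step.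

Step 10
Reactants: 15 (2R,3R)-2-(4-acetoxy-3-methoxybenzyl)-4-(tert-butyldimethylsilyloxy)-3-(3,4-dimethoxybenzyl)butanoic acid
Product: 16 (3R,4R,5S)-3-(4-acetoxy-3-methoxybenzyl)-4-[(tert-butyldimethylsilyloxy)methyl]-5-(3,4-dimethoxyphenyl)dihydrofuran-2(3H)-one (3,4-cis, 4,5-trans)
Conditions: undivided cell, graphite anode, Pt cathode, constant current (about 2 mA cm−2, 2.2 F mol−1), nBu4NPF6 (0.1 M), 2,6-lutidine (2 equiv), CH2Cl2/HFIP 9:1, 0 °C to rt
Reagents that add atoms: none
Why: This is an intramolecular anodic benzylic C–H acyloxylation (oxidative benzylic lactonisation of a 4-(alkoxyaryl)butanoic acid, the net change DDQ also brings about): ring B gives up one electron, lutidine removes a C7' proton from the radical cation, and a second electron transfer leaves a C7' cation stabilised as a quinoid oxocarbenium ion by the para 4'-methoxy group. The C9 carboxylate adds to this trigonal carbon in a 5-exo-trig closure, forming the C7'–O bond and the temporary ring D while H2 leaves at the cathode. The new C5 stereocentre is controlled by its neighbour C4: the benzyl and silyloxymethyl groups on C3 and C4 are already cis, so the aryl group avoids an all-cis ring only by ending trans to CH2OTBS, which is (5S) and maps onto the (S)-carbinol of 19. Site selectivity rests on three substrate features: the acetate should make ring A harder to oxidise than ring B by a few tenths of a volt, a C7 cation could be caught by the carboxylate only as a β-lactone, and the acetate blocks the ipso spirolactonisation that a free phenol or ether on this 3-arylpropanoic acid unit would invite. Friedel–Crafts attack by C6 of ring A, proton loss from C8' and aryl–aryl coupling are countered by the lutidine buffer, which makes deprotonation and O-capture fast and keeps the benzylic lactone from ionising again. Kolbe decarboxylation needs a much higher potential than the arene.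

Step 11
Reactants: 16 acetoxy lactone
Product: 17 (3R,4R,5S)-4-[(tert-butyldimethylsilyloxy)methyl]-5-(3,4-dimethoxyphenyl)-3-(4-hydroxy-3-methoxybenzyl)dihydrofuran-2(3H)-one
Conditions: pyrrolidine (1.5 equiv), CH2Cl2, 0 °C to rt
Reagents that add atoms: none
Why: Chemoselective aminolysis of an aryl ester, in which phenoxide is a far better leaving group than the lactone alkoxide so pyrrolidine takes only the acetyl group, and the acetate is removed before the silyl group so that no acetyl donor is present when alkoxides are freed in step 12.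

Step 12
Reactants: 17 phenol lactone
Product: 19 (3R,4R)-4-[(S)-(3,4-dimethoxyphenyl)(hydroxy)methyl]-3-(4-hydroxy-3-methoxybenzyl)dihydrofuran-2(3H)-one, via hydroxymethyl lactone 18 (not isolated)
Conditions: nBu4NF (2.5 equiv), THF, 0 °C to rt; AcOH quench
Reagents that add atoms: none
Why: Fluoride desilylation followed by translactonisation (intramolecular O-to-O acyl transfer, 5-exo-trig), in which the freed C9' oxygen adds to C9 to give a 2,6-dioxabicyclo[2.2.1]heptan-1-olate that expels the secondary benzylic oxygen, driven by the change from a 3,4-cis lactone of a secondary alcohol to a 3,4-trans lactone of a primary alcohol, and since only acyl–oxygen bonds break all three stereocentres keep their configuration.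

**Compound list**
1 | veratraldehyde (3,4-dimethoxybenzaldehyde) | COc1ccc(C=O)cc1OC | starting material
2 | dimethyl succinate | COC(=O)CCC(=O)OC | starting material
3 | (E)-4-(3,4-dimethoxyphenyl)-3-(methoxycarbonyl)but-3-enoic acid | COC(=O)/C(CC(=O)O)=C/c1ccc(OC)c(OC)c1 | intermediate
4 | (R)-4-(3,4-dimethoxyphenyl)-3-(methoxycarbonyl)butanoic acid | COC(=O)[C@H](Cc1ccc(OC)c(OC)c1)CC(=O)O | intermediate
5 | (R)-3-(3,4-dimethoxybenzyl)-4-hydroxybutanoic acid | OC[C@H](Cc1ccc(OC)c(OC)c1)CC(=O)O | intermediate
6 | (R)-4-(3,4-dimethoxybenzyl)dihydrofuran-2(3H)-one | O=C1C[C@@H](Cc2ccc(OC)c(OC)c2)CO1 | intermediate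
7 | [4-(benzyloxy)-3-methoxyphenyl]methanol | COc1cc(CO)ccc1OCc1ccccc1 | starting material
8 | 1-(benzyloxy)-4-(bromomethyl)-2-methoxybenzene | COc1cc(CBr)ccc1OCc1ccccc1 | intermediate
9 | lithium enolate of 6 | [Li+].[O-]C1=C[C@@H](Cc2ccc(OC)c(OC)c2)CO1 | intermediate
10 | (3R,4R)-3-[4-(benzyloxy)-3-methoxybenzyl]-4-(3,4-dimethoxybenzyl)dihydrofuran-2(3H)-one | COc1cc(C[C@H]2C(=O)OC[C@@H]2Cc2ccc(OC)c(OC)c2)ccc1OCc1ccccc1 | intermediate
11 | (3R,4R)-4-(3,4-dimethoxybenzyl)-3-(4-hydroxy-3-methoxybenzyl)dihydrofuran-2(3H)-one | COc1cc(C[C@H]2C(=O)OC[C@@H]2Cc2ccc(OC)c(OC)c2)ccc1O | intermediate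
12 | disodium (2R,3R)-3-(3,4-dimethoxybenzyl)-4-hydroxy-2-(3-methoxy-4-oxidobenzyl)butanoate | [Na+].[Na+].[O-]C(=O)[C@H](Cc1ccc([O-])c(OC)c1)[C@H](CO)Cc1ccc(OC)c(OC)c1 | intermediate
13 | tert-butyldimethylsilyl (2R,3R)-4-(tert-butyldimethylsilyloxy)-2-[4-(tert-butyldimethylsilyloxy)-3-methoxybenzyl]-3-(3,4-dimethoxybenzyl)butanoate | CC(C)(C)[Si](C)(C)OC(=O)[C@H](Cc1ccc(O[Si](C)(C)C(C)(C)C)c(OC)c1)[C@H](CO[Si](C)(C)C(C)(C)C)Cc1ccc(OC)c(OC)c1 | intermediate
14 | (2R,3R)-4-(tert-butyldimethylsilyloxy)-3-(3,4-dimethoxybenzyl)-2-(4-hydroxy-3-methoxybenzyl)butanoic acid | OC(=O)[C@H](Cc1ccc(O)c(OC)c1)[C@H](CO[Si](C)(C)C(C)(C)C)Cc1ccc(OC)c(OC)c1 | intermediate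
15 | (2R,3R)-2-(4-acetoxy-3-methoxybenzyl)-4-(tert-butyldimethylsilyloxy)-3-(3,4-dimethoxybenzyl)butanoic acid | OC(=O)[C@H](Cc1ccc(OC(C)=O)c(OC)c1)[C@H](CO[Si](C)(C)C(C)(C)C)Cc1ccc(OC)c(OC)c1 | intermediate
16 | (3R,4R,5S)-3-(4-acetoxy-3-methoxybenzyl)-4-[(tert-butyldimethylsilyloxy)methyl]-5-(3,4-dimethoxyphenyl)dihydrofuran-2(3H)-one | O=C1O[C@H](c2ccc(OC)c(OC)c2)[C@@H](CO[Si](C)(C)C(C)(C)C)[C@H]1Cc1ccc(OC(C)=O)c(OC)c1 | intermediate
17 | (3R,4R,5S)-4-[(tert-butyldimethylsilyloxy)methyl]-5-(3,4-dimethoxyphenyl)-3-(4-hydroxy-3-methoxybenzyl)dihydrofuran-2(3H)-one | O=C1O[C@H](c2ccc(OC)c(OC)c2)[C@@H](CO[Si](C)(C)C(C)(C)C)[C@H]1Cc1ccc(O)c(OC)c1 | intermediate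
18 | (3R,4R,5S)-5-(3,4-dimethoxyphenyl)-3-(4-hydroxy-3-methoxybenzyl)-4-(hydroxymethyl)dihydrofuran-2(3H)-one | O=C1O[C@H](c2ccc(OC)c(OC)c2)[C@@H](CO)[C@H]1Cc1ccc(O)c(OC)c1 | intermediate
19 | (3R,4R)-4-[(S)-(3,4-dimethoxyphenyl)(hydroxy)methyl]-3-(4-hydroxy-3-methoxybenzyl)dihydrofuran-2(3H)-one | COc1cc(C[C@H]2C(=O)OC[C@@H]2[C@H](O)c2ccc(OC)c(OC)c2)ccc1O | target

**Step count**
Total step count: 12.
Longest linear sequence: 11 (steps 1–3 and 5–12).

**Steps most likely to fail**

1. Step 10. Several processes could divert the C7' cation: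
   - capture by C6 of ring A (Friedel–Crafts closure to an aryltetralin);
   - loss of the C8' proton;
   - oxidative coupling of the ring B radical cation at the anode;
   - further oxidation of 16;
   - ring closure with poor facial selectivity.

   The fallback sets out from 11 and comes back at 19. It places the oxygen on the intact trans lactone at the ketone level and sets the carbinol by hydride delivery. Acetylation of 11 (Ac2O, pyridine) gives the O-acetyl derivative F1. DDQ in wet dioxane takes C7' through the alcohol to the aryl ketone, with water as the nucleophile and ring A again shielded by its acetate, giving the 7'-oxo-O-acetyl derivative F2. Corey–Bakshi–Shibata reduction follows (BH3·SMe2, THF, low temperature) with (R)-Me-CBS, the antipode that should give the (S)-carbinol by the usual aryl-large model. This gives the 4-O-acetate of the target F3. Pyrrolidine as in step 11 then gives 19.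

2. Step 12. The acyl shift may stall at 18, or the equilibrium between rings D and C may not lie far enough towards ring C. Basic fluoride may also epimerise C3 before the shift. The fallback sets out from 17 and comes back at 19, replacing the equilibrium by opening and a kinetically controlled closure.
   - nBu4NF buffered with AcOH gives 18, which is now isolated.
   - LiOH (THF/H2O, 0 °C) opens ring D to the dihydroxy acid F4, kept as its lithium salt, in which the α-centre does not epimerise.
   - Cold neutralisation to about pH 4, extraction and immediate treatment with EDC·HCl in CH2Cl2 at 0 °C (carbodiimide lactonisation) should acylate the unhindered primary C9' hydroxyl through the transition state leading to the trans ring, giving 19.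

3. Step 8. The primary silyl ether may be lost on acidification, followed by relactonisation back to 11. Cleavage of the aryl silyl ether may also be incomplete. The fallback sets out from 11 (through salt 12) and comes back at 14. It masks the carboxyl group as an ester that is released under neutral catalysis.
   - The dried salt 12 is alkylated with allyl bromide in DMF to the hydroxy bis-allyl compound F5.
   - F5 is silylated in the same flask (TBSCl, imidazole) to the silyl ether bis-allyl compound F6.
   - Pd(PPh3)4 (cat.) and morpholine in THF remove the allyl ester and the aryl allyl ether together (Tsuji–Trost deallylation).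
   - A wash at pH 4–5 gives 14.

**Further compounds**
F1 | step 10 | (3R,4R)-3-(4-acetoxy-3-methoxybenzyl)-4-(3,4-dimethoxybenzyl)dihydrofuran-2(3H)-one | COc1cc(C[C@H]2C(=O)OC[C@@H]2Cc2ccc(OC)c(OC)c2)ccc1OC(C)=O
F2 | step 10 | (3R,4R)-3-(4-acetoxy-3-methoxybenzyl)-4-(3,4-dimethoxybenzoyl)dihydrofuran-2(3H)-one | COc1cc(C[C@H]2C(=O)OC[C@@H]2C(=O)c2ccc(OC)c(OC)c2)ccc1OC(C)=O
F3 | step 10 | (3R,4R)-3-(4-acetoxy-3-methoxybenzyl)-4-[(S)-(3,4-dimethoxyphenyl)(hydroxy)methyl]dihydrofuran-2(3H)-one (4-O-acetate of the target) | COc1cc(C[C@H]2C(=O)OC[C@@H]2[C@H](O)c2ccc(OC)c(OC)c2)ccc1OC(C)=O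
F4 | step 12 | (2R,3R)-3-[(S)-(3,4-dimethoxyphenyl)(hydroxy)methyl]-4-hydroxy-2-(4-hydroxy-3-methoxybenzyl)butanoic acid | OC(=O)[C@H](Cc1ccc(O)c(OC)c1)[C@H](CO)[C@H](O)c1ccc(OC)c(OC)c1
F5 | step 8 | allyl (2R,3R)-2-[4-(allyloxy)-3-methoxybenzyl]-3-(3,4-dimethoxybenzyl)-4-hydroxybutanoate | C=CCOC(=O)[C@H](Cc1ccc(OCC=C)c(OC)c1)[C@H](CO)Cc1ccc(OC)c(OC)c1
F6 | step 8 | allyl (2R,3R)-2-[4-(allyloxy)-3-methoxybenzyl]-4-(tert-butyldimethylsilyloxy)-3-(3,4-dimethoxybenzyl)butanoate | C=CCOC(=O)[C@H](Cc1ccc(OCC=C)c(OC)c1)[C@H](CO[Si](C)(C)C(C)(C)C)Cc1ccc(OC)c(OC)c1
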